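The benzene ring is built, not bought. In the target, the oxygens at C3 and C6 are para, the side chain at C1 flanks C6–O and the hydrogen at C2 flanks C3–O: the substitution pattern that a Dötz benzannulation writes with a terminal alkyne. The key step therefore merges a C14 chain alkyne (methyl ester, both E alkenes and the C11′ stereocentre in place), the (1-tert-butoxyvinyl)(methoxy)carbene complex of zerovalent chromium and one CO ligand, forming C2–C3, C1–C6 and C5–C6 in one operation and giving a 4-methoxyphenol with three differentiated oxygens. The free C6–OH then directs formylation to C5; oxidation to the quinone, loss of tert-butyl and reduction complete the triol.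

Key step: step 9

Remark: ring atoms are C1 (side chain), C2 (H), C3 (OH), C4 (OH), C5 (CHO), C6 (OH) and chain atoms run from C1′ (benzylic) to C12′ (acid). The (S)-ligand in step 3 is assigned by analogy with the hydrogenation of tiglic acid to (S)-2-methylbutanoic acid and is to be confirmed on the first batch. The tert-butyl group is removed at the quinone stage on purpose, because there no phenol flanks the C2′=C3′ alkene.

Step 1
Reactants: 1 (2E,6E)-farnesyl acetate
Product: 2 (2E,6E,10E)-12-hydroxy-3,7,11-trimethyldodeca-2,6,10-trien-1-yl acetate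
Conditions: SeO2 (0.1 equiv), t-BuOOH (3 equiv), salicylic acid (0.1 equiv), CH2Cl2, 20 °C
Reagents that add atoms: selenium dioxide, O=[Se]=O; tert-butyl hydroperoxide, CC(C)(C)OO
Why: Catalytic allylic oxidation with SeO2 (ene reaction then [2,3]-sigmatropic shift, selenium reoxidised by the hydroperoxide) attacks the most electron-rich, terminal trisubstituted alkene at its (E)-methyl group, the acetate-bearing alkene being deactivated, so the (10E)-allylic alcohol should be the main product; any enal 3 formed already is carried into step 2.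

Step 2
Reactants: 2 (2E,6E,10E)-12-hydroxy-3,7,11-trimethyldodeca-2,6,10-trien-1-yl acetate
Product: 4 (2E,6E,10E)-12-acetoxy-2,6,10-trimethyldodeca-2,6,10-trienoic acid, via enal 3 (not isolated)
Conditions: MnO2, CH2Cl2, 20 °C; filter; then NaClO2, NaH2PO4, 2-methylbut-2-ene, t-BuOH/H2O, 0 → 20 °C
Reagents that add atoms: sodium chlorite, [Na+].[O-]Cl=O
Why: MnO2 oxidises only the allylic alcohol, and the Pinnick oxidation, with 2-methylbut-2-ene trapping hypochlorous acid, then takes the enal to the enoic acid without isomerising or chlorinating the alkenes and without touching the acetate.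

Step 3
Reactants: 4 (2E,6E,10E)-12-acetoxy-2,6,10-trimethyldodeca-2,6,10-trienoic acid
Product: 5 (2S,6E,10E)-12-acetoxy-2,6,10-trimethyldodeca-6,10-dienoic acid
Conditions: H2 (4 atm), Ru(OAc)2[(S)-H8-BINAP] (1 mol %), MeOH, 20 °C
Reagents that add atoms: none
Why: Carboxylate-directed asymmetric hydrogenation of an (E)-2-methylalk-2-enoic acid (the tiglic acid class) by a BINAP-type diphosphine complex of divalent ruthenium sets C2 (the later C11′) as S through face-selective hydrogen delivery within the chelated carboxylate, the ligand antipode being the one that turns tiglic acid into (S)-2-methylbutanoic acid; the two other trisubstituted alkenes lack the carboxylate anchor and should stay.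

Step 4
Reactants: 5 (2S,6E,10E)-12-acetoxy-2,6,10-trimethyldodeca-6,10-dienoic acid
Product: 7 methyl (2S,6E,10E)-12-hydroxy-2,6,10-trimethyldodeca-6,10-dienoate, via acetoxy methyl ester 6 (not isolated)
Conditions: MeI, K2CO3, DMF, 20 °C; then MeOH, 20 °C
Reagents that add atoms: iodomethane, CI
Why: SN2 methylation of the potassium carboxylate is followed by carbonate-catalysed transesterification of the allylic acetate with methanol; the base is too weak to enolise the α-methyl ester, so C2 should keep its configuration.

Step 5
Reactants: 7 methyl (2S,6E,10E)-12-hydroxy-2,6,10-trimethyldodeca-6,10-dienoate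
Product: 8 methyl (2S,6E,10E)-12-bromo-2,6,10-trimethyldodeca-6,10-dienoate
Conditions: PBr3 (0.4 equiv), pyridine (cat.), Et2O, −10 → 0 °C; used crude
Reagents that add atoms: phosphorus tribromide, BrP(Br)Br
Why: A primary allylic alcohol is converted into the bromide through its phosphite ester (SN2 by bromide), the standard entry to farnesyl-type bromides; cold, short contact keeps allylic transposition and E/Z leakage low and the ester is inert.

Step 6
Reactants: 8 methyl (2S,6E,10E)-12-bromo-2,6,10-trimethyldodeca-6,10-dienoate; 9 ethynyltrimethylsilane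
Product: 10 methyl (2S,6E,10E)-2,6,10-trimethyl-14-(trimethylsilyl)tetradeca-6,10-dien-13-ynoate
Conditions: CuI (20 mol %), K2CO3, n-Bu4NCl, DMF, 20 °C, argon
Reagents that add atoms: none
Why: Copper-catalysed allyl–alkynyl coupling: the copper acetylide formed from 9 and carbonate displaces the primary allylic bromide at the unhindered terminus (SN2 rather than SN2′) with the E geometry kept, and the silyl cap prevents a second allylation.

Step 7
Reactants: 10 methyl (2S,6E,10E)-2,6,10-trimethyl-14-(trimethylsilyl)tetradeca-6,10-dien-13-ynoate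
Product: 11 methyl (2S,6E,10E)-2,6,10-trimethyltetradeca-6,10-dien-13-ynoate
Conditions: K2CO3 (0.2 equiv), MeOH, 0 → 20 °C
Reagents that add atoms: none
Why: Methoxide-mediated protodesilylation of the alkynylsilane needs only catalytic carbonate at 0–20 °C, too mild to isomerise the skipped enyne to an allene or to epimerise C2.

Step 8
Reactants: 12 tert-butyl vinyl ether; 13 hexacarbonylchromium
Product: 16 pentacarbonyl[(1-tert-butoxyvinyl)(methoxy)carbene]chromium, via 1-tert-butoxyvinyllithium 14 (not isolated), via lithium acyl chromate 15 (not isolated)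
Conditions: t-BuLi, THF, −78 → 0 °C; Cr(CO)6, THF, −78 → 20 °C; then Me3OBF4, CH2Cl2, 0 °C; NaHCO3 work-up
Reagents that add atoms: trimethyloxonium tetrafluoroborate, C[O+](C)C.F[B-](F)(F)F
Why: Fischer carbene synthesis: oxygen-directed α-lithiation of the enol ether (as established for methyl and ethyl vinyl ether), addition of the vinyllithium to a CO ligand of Cr(CO)6, and O-methylation of the acyl chromate with the oxonium salt under non-acidic conditions that spare the enol ether.

Step 9
Reactants: 11 methyl (2S,6E,10E)-2,6,10-trimethyltetradeca-6,10-dien-13-ynoate; 16 pentacarbonyl[(1-tert-butoxyvinyl)(methoxy)carbene]chromium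
Product: 18 methyl (2S,6E,10E)-12-(4-tert-butoxy-2-hydroxy-5-methoxyphenyl)-2,6,10-trimethyldodeca-6,10-dienoate, via tricarbonylchromium arene complex 17 (not isolated)
Conditions: 16 (1.5 equiv), THF (0.05 M), 50 °C, argon; then air, light, Et2O, 20 °C
Reagents that add atoms: none
Why: Dötz benzannulation: at 50 °C complex 16 loses one CO, the terminal alkyne of 11 coordinates and inserts into the Cr=C bond with its substituted carbon next to chromium, CO insertion gives a chromium-bound dienylketene, and ring closure followed by enolisation gives the phenol, first as its Cr(CO)3 complex 17, from which air oxidation frees 18. The closest known reaction type is the benzannulation of alkenyl(alkoxy)carbene complexes of zerovalent chromium, 2-alkoxyalkenyl ones included, with terminal alkynes. The single ring closes by 6π-electrocyclisation of the ketene carbon onto the vinyl CH2 (formal [3+2+1]): carbene carbon becomes C3 (OMe), the vinyl carbons C4 (O-tert-butyl) and C5, CO becomes C6–OH and the alkyne carbons C1 and C2. No stereocentre is formed, and C11′ is remote and is not enolised in this neutral medium. The step needs regioselective insertion, secured by the size difference between CH2R and H on the alkyne, which places the chain next to the new hydroxyl, and phenol formation in preference to cyclobutenone or furan, which an alkenyl carbene, an ether solvent and moderate temperature favour. The ester and the trisubstituted alkenes should not react with the carbene at this temperature.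

Step 10
Reactants: 18 methyl (2S,6E,10E)-12-(4-tert-butoxy-2-hydroxy-5-methoxyphenyl)-2,6,10-trimethyldodeca-6,10-dienoate
Product: 19 methyl (2S,6E,10E)-12-(4-tert-butoxy-3-formyl-2-hydroxy-5-methoxyphenyl)-2,6,10-trimethyldodeca-6,10-dienoate
Conditions: MgCl2 (anhydrous), Et3N, (CH2O)n, MeCN, 80 °C; then 1 M HCl, 0 °C
Reagents that add atoms: paraformaldehyde (as formaldehyde), C=O
Why: Magnesium-mediated ortho-formylation of a phenol: the magnesium phenoxide adds to formaldehyde through a six-membered chelate at C5, the only free position ortho to C6–OH, and a second formaldehyde oxidises the benzylic alkoxide by hydride transfer; the basic medium should leave the aryl tert-butyl ether, the ester and the alkenes alone.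

Step 11
Reactants: 19 methyl (2S,6E,10E)-12-(4-tert-butoxy-3-formyl-2-hydroxy-5-methoxyphenyl)-2,6,10-trimethyldodeca-6,10-dienoate
Product: 20 (2S,6E,10E)-12-(4-tert-butoxy-3-formyl-2-hydroxy-5-methoxyphenyl)-2,6,10-trimethyldodeca-6,10-dienoic acid
Conditions: LiOH·H2O, THF/MeOH/H2O, 20 °C, argon; then 1 M HCl to pH 3, 0 °C
Reagents that add atoms: lithium hydroxide, [Li+].[OH-]
Why: Hydroxide saponification of the methyl ester (acyl–oxygen cleavage) at room temperature, run oxygen-free because the phenolate is electron-rich; an α-methyl alkanoate is not enolised under these conditions and the aldehyde has no α-hydrogen.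

Step 12
Reactants: 20 (2S,6E,10E)-12-(4-tert-butoxy-3-formyl-2-hydroxy-5-methoxyphenyl)-2,6,10-trimethyldodeca-6,10-dienoic acid
Product: 21 (2S,6E,10E)-12-(4-tert-butoxy-5-formyl-3,6-dioxocyclohexa-1,4-dien-1-yl)-2,6,10-trimethyldodeca-6,10-dienoic acid
Conditions: (NH4)2Ce(NO3)6 (2.5 equiv), MeCN/H2O (4:1), 0 °C, 15 min
Reagents that add atoms: water, O
Why: Oxidative demethylation of a 4-methoxyphenol by tetravalent cerium: two one-electron oxidations, attack of water at C3 and loss of methanol give the 1,4-quinone (carbonyls at C3 and C6) at 0 °C, conditions under which polyprenyl chains, aldehydes and carboxylic acids are routinely carried; any tert-butyl lost here only anticipates step 13.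

Step 13
Reactants: 21 (2S,6E,10E)-12-(4-tert-butoxy-5-formyl-3,6-dioxocyclohexa-1,4-dien-1-yl)-2,6,10-trimethyldodeca-6,10-dienoic acid
Product: 23 (2S,6E,10E)-12-(3-formyl-2,4,5-trihydroxyphenyl)-2,6,10-trimethyldodeca-6,10-dienoic acid, via hydroxyquinone 22 (not isolated)
Conditions: TFA/CH2Cl2 (1:10), 0 °C; evaporate; then Na2S2O4, EtOAc/H2O, 20 °C, argon
Reagents that add atoms: none
Why: In quinone 21 the C4 ether is a vinylogous tert-butyl ester, further activated by the C5 formyl group, so brief cold TFA should ionise it with loss of isobutene (the known unmasking of tert-butoxyquinones) at a stage where no phenol can add to the C2′=C3′ alkene; Na2S2O4 then reduces only the quinone of 22 to the hydroquinone, so the air-sensitive triol is released last and under reducing, oxygen-free conditions.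

Compound list
1 | (2E,6E)-farnesyl acetate | C/C(=C\COC(C)=O)CC/C=C(\C)CCC=C(C)C | starting material
2 | (2E,6E,10E)-12-hydroxy-3,7,11-trimethyldodeca-2,6,10-trien-1-yl acetate | C/C(=C\COC(C)=O)CC/C=C(\C)CC/C=C(\C)CO | intermediate
3 | (2E,6E,10E)-3,7,11-trimethyl-12-oxododeca-2,6,10-trien-1-yl acetate | C/C(=C\COC(C)=O)CC/C=C(\C)CC/C=C(\C)C=O | intermediate
4 | (2E,6E,10E)-12-acetoxy-2,6,10-trimethyldodeca-2,6,10-trienoic acid | C/C(=C\COC(C)=O)CC/C=C(\C)CC/C=C(\C)C(=O)O | intermediate
5 | (2S,6E,10E)-12-acetoxy-2,6,10-trimethyldodeca-6,10-dienoic acid | C/C(=C\COC(C)=O)CC/C=C(\C)CCC[C@H](C)C(=O)O | intermediate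
6 | methyl (2S,6E,10E)-12-acetoxy-2,6,10-trimethyldodeca-6,10-dienoate | C/C(=C\COC(C)=O)CC/C=C(\C)CCC[C@H](C)C(=O)OC | intermediate
7 | methyl (2S,6E,10E)-12-hydroxy-2,6,10-trimethyldodeca-6,10-dienoate | C/C(=C\CO)CC/C=C(\C)CCC[C@H](C)C(=O)OC | intermediate
8 | methyl (2S,6E,10E)-12-bromo-2,6,10-trimethyldodeca-6,10-dienoate | C/C(=C\CBr)CC/C=C(\C)CCC[C@H](C)C(=O)OC | intermediate
9 | ethynyltrimethylsilane | C#C[Si](C)(C)C | starting material
10 | methyl (2S,6E,10E)-2,6,10-trimethyl-14-(trimethylsilyl)tetradeca-6,10-dien-13-ynoate | C/C(=C\CC#C[Si](C)(C)C)CC/C=C(\C)CCC[C@H](C)C(=O)OC | intermediate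
11 | methyl (2S,6E,10E)-2,6,10-trimethyltetradeca-6,10-dien-13-ynoate | C/C(=C\CC#C)CC/C=C(\C)CCC[C@H](C)C(=O)OC | intermediate
12 | tert-butyl vinyl ether | C=COC(C)(C)C | starting material
13 | hexacarbonylchromium | O=C=[Cr](=C=O)(=C=O)(=C=O)(=C=O)=C=O | starting material
14 | 1-tert-butoxyvinyllithium | [Li]C(=C)OC(C)(C)C | intermediate
15 | lithium pentacarbonyl(2-tert-butoxyacryloyl)chromate | [Li+].[O-]C(C(=C)OC(C)(C)C)=[Cr](=C=O)(=C=O)(=C=O)(=C=O)=C=O | intermediate
16 | pentacarbonyl[(1-tert-butoxyvinyl)(methoxy)carbene]chromium | COC(C(=C)OC(C)(C)C)=[Cr](=C=O)(=C=O)(=C=O)(=C=O)=C=O | intermediate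
17 | tricarbonylchromium complex of phenol 18, chromium bound to the face of the benzene ring (written as two parts because the ring-to-metal bonding has no SMILES form) | C/C(=C\Cc1cc(OC)c(OC(C)(C)C)cc1O)CC/C=C(\C)CCC[C@H](C)C(=O)OC.O=C=[Cr](=C=O)=C=O | intermediate
18 | methyl (2S,6E,10E)-12-(4-tert-butoxy-2-hydroxy-5-methoxyphenyl)-2,6,10-trimethyldodeca-6,10-dienoate | C/C(=C\Cc1cc(OC)c(OC(C)(C)C)cc1O)CC/C=C(\C)CCC[C@H](C)C(=O)OC | intermediate
19 | methyl (2S,6E,10E)-12-(4-tert-butoxy-3-formyl-2-hydroxy-5-methoxyphenyl)-2,6,10-trimethyldodeca-6,10-dienoate | C/C(=C\Cc1cc(OC)c(OC(C)(C)C)c(C=O)c1O)CC/C=C(\C)CCC[C@H](C)C(=O)OC | intermediate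
20 | (2S,6E,10E)-12-(4-tert-butoxy-3-formyl-2-hydroxy-5-methoxyphenyl)-2,6,10-trimethyldodeca-6,10-dienoic acid | C/C(=C\Cc1cc(OC)c(OC(C)(C)C)c(C=O)c1O)CC/C=C(\C)CCC[C@H](C)C(=O)O | intermediate
21 | (2S,6E,10E)-12-(4-tert-butoxy-5-formyl-3,6-dioxocyclohexa-1,4-dien-1-yl)-2,6,10-trimethyldodeca-6,10-dienoic acid | C/C(=C\CC1=CC(=O)C(OC(C)(C)C)=C(C=O)C1=O)CC/C=C(\C)CCC[C@H](C)C(=O)O | intermediate
22 | (2S,6E,10E)-12-(5-formyl-4-hydroxy-3,6-dioxocyclohexa-1,4-dien-1-yl)-2,6,10-trimethyldodeca-6,10-dienoic acid | C/C(=C\CC1=CC(=O)C(O)=C(C=O)C1=O)CC/C=C(\C)CCC[C@H](C)C(=O)O | intermediate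
23 | (2S,6E,10E)-12-(3-formyl-2,4,5-trihydroxyphenyl)-2,6,10-trimethyldodeca-6,10-dienoic acid | C/C(=C\Cc1cc(O)c(O)c(C=O)c1O)CC/C=C(\C)CCC[C@H](C)C(=O)O | target

Total step count: 13. Longest linear sequence: 12 steps (steps 1–7 and 9–13); step 8 is a one-step side branch.

Steps most likely to fail

Step 9. The carbene may decompose, or the alkyne may insert without CO uptake or ring closure, so that cyclobutenone, furan or oligomer formation outruns benzannulation. Fallback: the arene is taken ready-made and the chain is attached by phenoxide C-allylation, setting out from bromide 8 (steps 6–8 are then not needed). Commercial isovanillin (3-hydroxy-4-methoxybenzaldehyde) is O-tert-butylated with isobutene and catalytic TfOH in CH2Cl2 at −78 °C to 3-tert-butoxy-4-methoxybenzaldehyde F1. Baeyer–Villiger oxidation with mCPBA gives 3-tert-butoxy-4-methoxyphenyl formate F2, which K2CO3 in MeOH cleaves to 3-tert-butoxy-4-methoxyphenol F3. F3 is then C-allylated with 8 in toluene in the presence of NaH; the para position is blocked by OMe and the ortho position between the two oxygens is shielded, so the chain should enter at the free ortho carbon. This gives phenol 18, where the route is rejoined.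

Step 10. Hydroxymethylation at a carbon flanked by two oxygens may stall, or the in-flask hydride transfer may fail, so that methoxymethyl ethers or diarylmethanes form instead of the aldehyde. Fallback: carbon–carbon bond formation and oxidation are separated, setting out from 18. Phenylboronic acid, paraformaldehyde and catalytic propionic acid in refluxing toluene with water removal tie phenol and formaldehyde into methyl (2S,6E,10E)-12-(5-tert-butoxy-6-methoxy-2-phenyl-4H-1,3,2-benzodioxaborin-8-yl)-2,6,10-trimethyldodeca-6,10-dienoate F4. Exchange with propane-1,3-diol frees methyl (2S,6E,10E)-12-[4-tert-butoxy-2-hydroxy-3-(hydroxymethyl)-5-methoxyphenyl]-2,6,10-trimethyldodeca-6,10-dienoate F5. MnO2 in CH2Cl2 then oxidises the benzylic alcohol to aldehyde 19, where the route is rejoined.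

Step 13. Acid ionisation of the tert-butyl group may be accompanied by protonation of the trisubstituted alkenes or by breakdown of the electrophilic formylquinone, and the triol may reoxidise during isolation. Fallback: the tert-butyl ether is removed before the ring is oxidised, by chelation-directed Lewis-acid dealkylation, setting out from acid 20. BCl3 in CH2Cl2 at −78 °C, bound to the formyl oxygen, cleaves only the neighbouring C4 ether (tert-butyl leaves as its chloride; the C3 methyl ether stays at this temperature) and gives (2S,6E,10E)-12-(3-formyl-2,4-dihydroxy-5-methoxyphenyl)-2,6,10-trimethyldodeca-6,10-dienoic acid F6. Oxidation of F6 with (NH4)2Ce(NO3)6 in aqueous MeCN at 0 °C gives hydroxyquinone 22 directly, where the route is rejoined; 22 is reduced with Na2S2O4 to 23 as in the second stage of step 13.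

Further compounds
F1 | step 9 | 3-tert-butoxy-4-methoxybenzaldehyde | COc1ccc(C=O)cc1OC(C)(C)C
F2 | step 9 | 3-tert-butoxy-4-methoxyphenyl formate | COc1ccc(OC=O)cc1OC(C)(C)C
F3 | step 9 | 3-tert-butoxy-4-methoxyphenol | COc1ccc(O)cc1OC(C)(C)C
F4 | step 10 | methyl (2S,6E,10E)-12-(5-tert-butoxy-6-methoxy-2-phenyl-4H-1,3,2-benzodioxaborin-8-yl)-2,6,10-trimethyldodeca-6,10-dienoate | C/C(=C\Cc1cc(OC)c(OC(C)(C)C)c2COB(c3ccccc3)Oc12)CC/C=C(\C)CCC[C@H](C)C(=O)OC
F5 | step 10 | methyl (2S,6E,10E)-12-[4-tert-butoxy-2-hydroxy-3-(hydroxymethyl)-5-methoxyphenyl]-2,6,10-trimethyldodeca-6,10-dienoate | C/C(=C\Cc1cc(OC)c(OC(C)(C)C)c(CO)c1O)CC/C=C(\C)CCC[C@H](C)C(=O)OC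
F6 | step 13 | (2S,6E,10E)-12-(3-formyl-2,4-dihydroxy-5-methoxyphenyl)-2,6,10-trimethyldodeca-6,10-dienoic acid | C/C(=C\Cc1cc(OC)c(O)c(C=O)c1O)CC/C=C(\C)CCC[C@H](C)C(=O)O
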